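Amber at 45 °C and autumn at 50 °C are close in temperature, but amber held twice autumn's nucleophile, and it ended with target at 84% against side product at 15%. The question is whether autumn's smaller charge keeps target ahead.

in all of them: electrophile 23 mM
- teal: nucleophile 1.3 equiv; free base 1.2 equiv; temperature 31 °C; run made earlier
- amber: nucleophile 2.1 equiv; free base 1.2 equiv; temperature 45 °C; run made earlier
- winter: nucleophile 0.950 equiv; free base 1.20 equiv; temperature 25 °C; time 2.5 h
- autumn: nucleophile 0.950 equiv; free base 1.20 equiv; temperature 50 °C; time 2.5 h

| run | time / min | target / % | electrophile / % | side product / % |
|---|---|---|---|---|
| teal | 30.0 | 59 | 19 | 18 |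
| teal | 60.0 | 62 | 10 | 27 |
| teal | 90.0 | 63 | 7 | 34 |
| teal | 120 | 62 | 4 | 37 |
| amber | 6.00 | 79 | 6 | 14 |
| amber | 15.0 | 82 | 0 | 15 |
| amber | 30.0 | 83 | 0 | 15 |
| amber | 40.0 | 84 | 4 | 15 |

(scatter of a reading: 2 percentage points)

- percentages count the electrophile that a species holds: one side product counts as two

- which of these there is most of at the end, counted by the electrophile in it, winter (side product / target / electrophile)
- which of these there is most of at the end, counted by the electrophile in it, autumn (side product / target / electrophile)
- final amount of the leader among these, as a percentage of the electrophile charged, in winter
- final amount of the leader among these, as a percentage of the electrophile charged, in autumn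

Taking side product as target plus electrophile, as the forecast does, each electrophile consumed goes one of two ways. It meets nucleophile and gives target, or it meets a target and the pair becomes side product, which counts as two. Target plus half the side product therefore counts the electrophile that met nucleophile. That count divided by target plus side product is the split, a selectivity. Target and side product are equal at a split of 0.750, the crossing, and below it side product leads.

The last readings give a split of 0.813 in teal and 0.924 in amber, each carrying the scatter of 2 percentage points. These two runs differ in charge and temperature together. My own reckoning lays the whole change on the charge: the ratio of electrophile lost to the side step over electrophile sent to nucleophile falls as the charge to the power 2.15. At 0.950 equiv this gives an end split of 0.689, below the crossing, so finished autumn should hold target 37.8% and side product 62.2%. Teal's split fell from 0.883 at 30.0 min to 0.813 at 120 min, so a winter still unfinished at 2.5 h should stand above the end split of 0.689; this reckoning does not say by how much, and it leaves winter's leader open.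

The forecast names target at 44% in winter and target at 62% in autumn, on the ground that “Higher temperature therefore favours the target”. In autumn its leader is target and mine is side product.

Winter gives target at 45.5% and side product at 39.2%, a split of 0.769. Autumn gives side product at 60.2% and target at 39.8%, a split of 0.699, below the crossing.

    electrophile + nucleophile → acid set free + target (k = 5.80 M⁻¹ min⁻¹, Ea = 46.0 kJ mol⁻¹)
    acid set free + free base ⇌ salt of the base (K = 1.30 × 10⁵ M⁻¹, k = 5.30 M⁻¹ min⁻¹, Ea = 41.0 kJ mol⁻¹, ΔH = −41.0 kJ mol⁻¹)
    electrophile + target → side product (k = 0.410 M⁻¹ min⁻¹, Ea = 73.0 kJ mol⁻¹)
    nucleophile + acid set free ⇌ protonated nucleophile, settled at all times (K = 18000 M⁻¹, ΔH = −35.0 kJ mol⁻¹)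
    (constants at 25 °C)

A neighbour of winter charged with 0.570 equiv of nucleophile, all else held, ends with target at 26.6% and electrophile at 34.9%. Its split is 0.704, below the crossing, and side product leads there at 38.5%.

The runs come from a simulation on assumed constants; noise was put on by code.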